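**Assumption:** Locants C1–C15 are germacrane locants of the target: C6 is the lactone carbinol, C7 the ring-fusion CH, C8 the ester carbinol, C1/C10 the oxirane and C15 the CH2OH. The D-fructose-derived Shi ketone is bought.

## Retrosynthetic overview
1. The ten-membered ring is closed last, by diene–ene ring-closing metathesis across C2=C3, followed by removal of the C15 silyl ether.
2. The C8 ester comes from (Z)-4-acetoxy-3-methylbut-2-enoic acid. The α-methylene lactone comes from a C6-O-phosphonoacetate carbanion that opens a C7–C8 oxirane 5-exo (forms C7–C11, frees O8), then HWE with CH2O.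
3. C5–C6 comes from Felkin addition of a geometrically defined dienyllithium to a bis-epoxy aldehyde.
4. Key step: both oxiranes (C1–C10, kept; C7–C8, sacrificial) are made from one achiral skipped trienol in a single double Shi epoxidation. This sets C1, C10, C7 and C8.
5. Ring order: two oxiranes together, then the γ-lactone (consumes one oxirane), then the ten-membered carbocycle.

## Route

Step 1
Reactants: 1 prop-2-yn-1-ol; 2 3-bromoprop-1-yne
Product: 3 hexa-2,5-diyn-1-ol
Conditions: CuI (10 mol %), Bu4NCl (cat.), Na2CO3, DMF, rt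
Reagents that add atoms: none
Why: Cu(I)-catalysed coupling of a copper acetylide with a propargylic halide (Jeffery-type sp–sp3 coupling) gives the skipped diyne without protecting the alcohol.

Step 2
Reactants: 3 hexa-2,5-diyn-1-ol
Product: 4 (2E)-hex-2-en-5-yn-1-ol
Conditions: LiAlH4, THF, 0 °C to rt; H2O
Reagents that add atoms: none
Why: Alkoxide-directed trans-hydroalumination reduces only the propargylic-alcohol alkyne and gives the E-olefin, while the remote terminal alkyne is merely deprotonated.

Step 3
Reactants: 4 (2E)-hex-2-en-5-yn-1-ol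
Product: 6 (2E,5E)-5-methylocta-2,5,7-trien-1-ol, via alkenylalane 5 (not isolated)
Conditions: AlMe3 (3 equiv), Cp2ZrCl2 (25 mol %), CH2Cl2, 0 °C to rt; then vinyl bromide, Pd(PPh3)4 (5 mol %), ZnCl2 (cat.), THF, rt; H2O
Reagents that add atoms: trimethylaluminium C[Al](C)C; vinyl bromide C=CBr
Why: Negishi Zr-catalysed syn-carboalumination places CH3 on C10 and Al on C1, and the Pd-catalysed alkenyl–alkenyl Negishi coupling proceeds with retention, so C10=C1 is formed as the E isomer.

Step 4 (key step)
Reactants: 6 (2E,5E)-5-methylocta-2,5,7-trien-1-ol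
Product: 8 [(2R,3R)-3-{[(2R,3R)-3-ethenyl-2-methyloxiran-2-yl]methyl}oxiran-2-yl]methanol, via vinyl-oxirane monoepoxide 7 (not isolated)
Conditions: D-fructose-derived Shi ketone (0.6 equiv), Oxone (3 equiv), K2CO3, Bu4NHSO4 (cat.), MeCN–DMM / Na2B4O7–EDTA buffer (pH 10.5), 0 °C
Reagents that add atoms: potassium peroxymonosulfate (Oxone) [K+].OOS(=O)(=O)[O-]
Why: In the Shi asymmetric epoxidation the spiro transition state delivers oxygen in the same (R,R) sense to the trisubstituted diene olefin and to the trans allylic-alcohol olefin and leaves the terminal vinyl group alone, so two oxiranes and C1, C10, C7 and C8 are set by reagent control in one flask, with statistical (Horeau) upgrading of the ee of the major diastereomer.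

Step 5
Reactants: 8 bis-epoxy alcohol
Product: 9 (2S,3R)-3-{[(2R,3R)-3-ethenyl-2-methyloxiran-2-yl]methyl}oxirane-2-carbaldehyde
Conditions: TPAP (5 mol %), NMO, 4 Å MS, CH2Cl2, 0 °C to rt
Reagents that add atoms: none
Why: The neutral Ley–Griffith oxidation converts 2,3-epoxy alcohols into epoxy aldehydes without touching either oxirane; the C7 descriptor changes only through CIP priority.

Step 6
Reactants: 10 3-(trimethylsilyl)prop-2-yn-1-ol
Product: 12 (2E)-2-[(trimethylsilyl)methylidene]but-3-en-1-ol, via chelated dienylmagnesium 11 (not isolated)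
Conditions: vinylMgCl (3 equiv), CuI (10 mol %), THF–toluene, reflux; H2O
Reagents that add atoms: vinylmagnesium chloride C=C[Mg]Cl
Why: Chelation-controlled anti-carbomagnesiation of a propargylic alkoxide (Duboudin/Fallis type) puts the vinyl group on the carbinol-side carbon and Mg on the silyl-bearing carbon cis to CH2O, so after protonation the silyl group lies cis to the vinyl group.

Step 7
Reactants: 12 (2E)-2-[(trimethylsilyl)methylidene]but-3-en-1-ol
Product: 13 tert-butyl(dimethyl){[(2E)-2-[(trimethylsilyl)methylidene]but-3-en-1-yl]oxy}silane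
Conditions: TBSCl, imidazole, DMF, rt
Reagents that add atoms: tert-butyldimethylsilyl chloride CC(C)(C)[Si](C)(C)Cl
Why: Standard silylation masks the future C15 hydroxyl as the only protecting group of the route.

Step 8
Reactants: 13 dienylsilane TBS ether
Product: 14 tert-butyl{[(2E)-2-(iodomethylidene)but-3-en-1-yl]oxy}dimethylsilane
Conditions: NIS, MeCN, 0 °C, dark
Reagents that add atoms: N-iodosuccinimide O=C1CCC(=O)N1I
Why: Ipso-iododesilylation through the β-silyl (allylic) cation occurs with retention, which places iodine cis to the vinyl group as the C4=C5 geometry requires.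

Step 9
Reactants: 14 dienyl iodide; 9 bis-epoxy aldehyde
Product: 16 (1R,2E)-3-({[tert-butyl(dimethyl)silyl]oxy}methyl)-1-[(2R,3R)-3-{[(2R,3R)-3-ethenyl-2-methyloxiran-2-yl]methyl}oxiran-2-yl]penta-2,4-dien-1-ol, via dienyllithium 15 (not isolated)
Conditions: 14, t-BuLi (2 equiv), Et2O, −78 °C; then 9, THF, −78 °C; H2O at −78 °C
Reagents that add atoms: none
Why: Iodine–lithium exchange is stereoretentive, and polar Felkin–Anh 1,2-addition anti to the oxirane C–O bond favours the anti (erythro) epoxy alcohol, i.e. (6R); about 3:1 is expected and the syn epimer is removed by chromatography.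

Step 10
Reactants: 16 anti-epoxy alcohol; 17 (diethoxyphosphoryl)acetic acid
Product: 18 (diethoxyphosphoryl)acetate ester of 16 at O6
Conditions: DCC, DMAP (cat.), CH2Cl2, 0 °C
Reagents that add atoms: none
Why: Steglich esterification acylates the only free hydroxyl under neutral conditions that both oxiranes tolerate.

Step 11
Reactants: 18 O6-phosphonoacetate
Product: 20 (4R,5R)-5-[(1E)-2-({[tert-butyl(dimethyl)silyl]oxy}methyl)buta-1,3-dien-1-yl]-4-{(1R)-2-[(2R,3R)-3-ethenyl-2-methyloxiran-2-yl]-1-hydroxyethyl}-3-methylideneoxolan-2-one, via phosphono-lactone 19 (not isolated)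
Conditions: NaH (1.05 equiv), THF, 0 to 40 °C; then (CH2O)n, rt
Reagents that add atoms: formaldehyde C=O
Why: The stabilised carbanion opens the adjacent oxirane 5-exo-tet at C7 with inversion (giving the trans lactone and keeping the 8R carbinol), the liberated alkoxide is quenched by the acidic C11–H, and the resulting phosphonate anion undergoes Horner–Wadsworth–Emmons methylenation.

Step 12
Reactants: 1 prop-2-yn-1-ol
Product: 22 (2Z)-3-iodo-2-methylprop-2-en-1-ol, via chelated alkenylmagnesium 21 (not isolated)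
Conditions: MeMgBr (2.5 equiv), CuI (cat.), Et2O–THF, −10 °C to rt; then I2, −20 °C; H2O
Reagents that add atoms: methylmagnesium bromide C[Mg]Br; iodine II
Why: Duboudin Cu-catalysed anti-carbomagnesiation gives the oxygen-chelated alkenylmagnesium, whose iodinolysis with retention leaves iodine cis to CH2OH.

Step 13
Reactants: 22 (2Z)-3-iodo-2-methylprop-2-en-1-ol
Product: 23 (2Z)-3-iodo-2-methylprop-2-en-1-yl acetate
Conditions: Ac2O, pyridine, 0 °C to rt
Reagents that add atoms: acetic anhydride CC(=O)OC(C)=O
Why: Acetylation before the carboxyl group exists blocks the otherwise spontaneous closure of the Z-hydroxy acid to the butenolide.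

Step 14
Reactants: 23 (2Z)-3-iodo-2-methylprop-2-en-1-yl acetate
Product: 24 (2Z)-4-acetoxy-3-methylbut-2-enoic acid
Conditions: Pd(OAc)2 (5 mol %), PPh3 (10 mol %), CO (1 atm), H2O, Et3N, DMF, 40 °C
Reagents that add atoms: carbon monoxide [C-]#[O+]; water O
Why: In the Pd-catalysed hydroxycarbonylation, oxidative addition into the C–I bond is much faster than ionisation of the allylic acetate and proceeds with retention, so the Z acid is obtained.

Step 15
Reactants: 20 hydroxy α-methylene lactone; 24 (2Z)-4-acetoxy-3-methylbut-2-enoic acid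
Product: 25 C8 (2Z)-4-acetoxy-3-methylbut-2-enoate of 20
Conditions: DCC, DMAP (cat.), CH2Cl2, −10 to 0 °C
Reagents that add atoms: none
Why: Low-temperature Steglich esterification acylates the single free (8R) hydroxyl with retention at C8 and without Z/E drift of the β,β-disubstituted enoate.

Step 16
Reactants: 25 seco-tetraene ester
Product: 26 15-O-TBS ether of the target
Conditions: Grubbs II (15 mol %), 1,4-benzoquinone (cat.), toluene (0.5 mM), 80 °C
Reagents that add atoms: none
Why: Diene–ene ring-closing metathesis engages only the two terminal vinyl groups (the α-methylene lactone and the trisubstituted olefins are spectators), and the trans-lactone, trans-oxirane and cis-C4=C5 units allow only the Z-C2=C3 ten-membered ring.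

Step 17
Reactants: 26 15-O-TBS ether of the target
Product: 27 target CNP0292814.1
Conditions: Et3N·3HF, MeCN–THF, 0 °C to rt
Reagents that add atoms: none
Why: Buffered fluoride desilylation frees the primary allylic alcohol while the vinyl oxirane, both esters and the Michael acceptor survive.

## Compound list
1 | prop-2-yn-1-ol | C#CCO | starting material
2 | 3-bromoprop-1-yne | C#CCBr | starting material
3 | hexa-2,5-diyn-1-ol | OCC#CCC#C | intermediate
4 | (2E)-hex-2-en-5-yn-1-ol | OC/C=C/CC#C | intermediate
5 | alkenylalane: dimethyl[(1E,4E)-6-(dimethylalumanyloxy)-2-methylhexa-1,4-dienyl]alumane | C[Al](C)/C=C(\C)C/C=C/CO[Al](C)C | intermediate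
6 | (2E,5E)-5-methylocta-2,5,7-trien-1-ol | OC/C=C/C/C(C)=C/C=C | intermediate
7 | (2E)-4-[(2R,3R)-3-ethenyl-2-methyloxiran-2-yl]but-2-en-1-ol | OC/C=C/C[C@@]1(C)O[C@@H]1C=C | intermediate
8 | [(2R,3R)-3-{[(2R,3R)-3-ethenyl-2-methyloxiran-2-yl]methyl}oxiran-2-yl]methanol | OC[C@H]1O[C@@H]1C[C@@]2(C)O[C@@H]2C=C | intermediate
9 | (2S,3R)-3-{[(2R,3R)-3-ethenyl-2-methyloxiran-2-yl]methyl}oxirane-2-carbaldehyde | O=C[C@H]1O[C@@H]1C[C@@]2(C)O[C@@H]2C=C | intermediate
10 | 3-(trimethylsilyl)prop-2-yn-1-ol | C[Si](C)(C)C#CCO | starting material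
11 | chelated dienylmagnesium alkoxide (Mg cis to CH2O, SiMe3 cis to vinyl) | C[Si](C)(C)/C([Mg]Cl)=C(/CO[Mg]Cl)C=C | intermediate
12 | (2E)-2-[(trimethylsilyl)methylidene]but-3-en-1-ol | C[Si](C)(C)/C=C(/CO)C=C | intermediate
13 | TBS ether of 12 | C[Si](C)(C)/C=C(/CO[Si](C)(C)C(C)(C)C)C=C | intermediate
14 | tert-butyl{[(2E)-2-(iodomethylidene)but-3-en-1-yl]oxy}dimethylsilane | I/C=C(/CO[Si](C)(C)C(C)(C)C)C=C | intermediate
15 | dienyllithium from 14 (Li cis to vinyl) | [Li]/C=C(/CO[Si](C)(C)C(C)(C)C)C=C | intermediate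
16 | anti-epoxy alcohol (6R,7R,8R,10R,1R) | O[C@H](/C=C(CO[Si](C)(C)C(C)(C)C)\C=C)[C@H]1O[C@@H]1C[C@@]2(C)O[C@@H]2C=C | intermediate
17 | (diethoxyphosphoryl)acetic acid | CCOP(=O)(OCC)CC(=O)O | starting material
18 | O6-(diethoxyphosphoryl)acetate of 16 | CCOP(=O)(OCC)CC(=O)O[C@H](/C=C(CO[Si](C)(C)C(C)(C)C)\C=C)[C@H]1O[C@@H]1C[C@@]2(C)O[C@@H]2C=C | intermediate
19 | α-(diethoxyphosphoryl)-γ-lactone with free 8-OH (C11 epimers, present as sodium salt) | CCOP(=O)(OCC)C1C(=O)O[C@H](/C=C(CO[Si](C)(C)C(C)(C)C)\C=C)[C@H]1[C@H](O)C[C@@]2(C)O[C@@H]2C=C | intermediate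
20 | hydroxy α-methylene-γ-lactone (6R,7R,8R,10R,1R) | C=C1C(=O)O[C@H](/C=C(CO[Si](C)(C)C(C)(C)C)\C=C)[C@H]1[C@H](O)C[C@@]2(C)O[C@@H]2C=C | intermediate
21 | chelated (Z)-alkenylmagnesium alkoxide | Br[Mg]/C=C(/C)CO[Mg]Br | intermediate
22 | (2Z)-3-iodo-2-methylprop-2-en-1-ol | I/C=C(/C)CO | intermediate
23 | (2Z)-3-iodo-2-methylprop-2-en-1-yl acetate | I/C=C(/C)COC(C)=O | intermediate
24 | (2Z)-4-acetoxy-3-methylbut-2-enoic acid | OC(=O)/C=C(/C)COC(C)=O | intermediate
25 | seco ester (RCM precursor) | C=C1C(=O)O[C@H](/C=C(CO[Si](C)(C)C(C)(C)C)\C=C)[C@H]1[C@H](OC(=O)/C=C(/C)COC(C)=O)C[C@@]2(C)O[C@@H]2C=C | intermediate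
26 | 15-O-TBS ether of the target | C=C1C(=O)O[C@@H]2/C=C(CO[Si](C)(C)C(C)(C)C)\C=C/[C@H]3O[C@]3(C)C[C@@H](OC(=O)/C=C(/C)COC(C)=O)[C@@H]12 | intermediate
27 | CNP0292814.1 (1R,6R,7R,8R,10R) | C=C1C(=O)O[C@@H]2/C=C(CO)\C=C/[C@H]3O[C@]3(C)C[C@@H](OC(=O)/C=C(/C)COC(C)=O)[C@@H]12 | target

## Step count and risks
**Total steps:** 17.
**Longest linear sequence:** 11 (steps 1–5, 9–11, 15–17).

**Most likely to fail, first: step 16.** Closing a strained ten-membered ring by RCM can lose to oligomerisation or to attack on the inner diene olefin. The fallback closes the carbocycle before the lactone exists, when the chain is more flexible and carries fewer olefins.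
- It sets out from 16, and RCM gives the macrocyclic bis-epoxy alcohol F3.
- Steglich acylation with 17 gives the macrocyclic phosphonoacetate F4.
- NaH triggers the oxirane opening across the ring to the macrocyclic phosphono-lactone F5.
- Formaldehyde then gives the macrocyclic hydroxy α-methylene lactone F6.
- Esterification with 24 comes back to the route at 26.

**Second: step 11.** The phosphonate carbanion may open the oxirane sluggishly or 6-endo. The fallback swaps the carbanion/HWE logic for nucleophilic phosphine catalysis. It sets out from 16, which acryloyl chloride and Et3N convert into the O6-acrylate F2. PMe3 in t-BuOH adds to the acrylate, the α-carbon opens the oxirane 5-exo, and loss of the phosphine (Morita–Baylis–Hillman-type alkylation) delivers the methylene lactone directly, coming back at 20.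

**Third: step 4.** The allylic-alcohol olefin is the slower partner and the diastereomers may be hard to separate. The fallback splits the task between two different control elements. It sets out from 6, and Sharpless asymmetric epoxidation (Ti(OiPr)4, D-(−)-DET, TBHP, 4 Å MS, −20 °C) touches only the allylic-alcohol olefin and gives the dienyl epoxy alcohol F1. A single Shi epoxidation then only has to find the trisubstituted diene terminus, and the sequence comes back at 8.

## Further compounds
F1 | step 4 | [(2R,3R)-3-[(2E)-2-methylpenta-2,4-dien-1-yl]oxiran-2-yl]methanol | OC[C@H]1O[C@@H]1C/C(C)=C/C=C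
F2 | step 11 | O6-acrylate of 16 | C=CC(=O)O[C@H](/C=C(CO[Si](C)(C)C(C)(C)C)\C=C)[C@H]1O[C@@H]1C[C@@]2(C)O[C@@H]2C=C
F3 | step 16 | macrocyclic 1,10:7,8-bis-epoxy-6-ol (2Z, 4,5-cis, 15-OTBS) | O[C@@H]1/C=C(CO[Si](C)(C)C(C)(C)C)\C=C/[C@H]2O[C@]2(C)C[C@H]3O[C@H]13
F4 | step 16 | O6-(diethoxyphosphoryl)acetate of F3 | CCOP(=O)(OCC)CC(=O)O[C@@H]1/C=C(CO[Si](C)(C)C(C)(C)C)\C=C/[C@H]2O[C@]2(C)C[C@H]3O[C@H]13
F5 | step 16 | macrocyclic α-(diethoxyphosphoryl) lactone with free 8-OH | CCOP(=O)(OCC)C1C(=O)O[C@@H]2/C=C(CO[Si](C)(C)C(C)(C)C)\C=C/[C@H]3O[C@]3(C)C[C@@H](O)[C@@H]12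
F6 | step 16 | macrocyclic 8-hydroxy α-methylene lactone (15-OTBS) | C=C1C(=O)O[C@@H]2/C=C(CO[Si](C)(C)C(C)(C)C)\C=C/[C@H]3O[C@]3(C)C[C@@H](O)[C@@H]12
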